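## Retrosynthetic overview

1. Assumption: the target is a flat flavone with no stereocenters, so "single enantiomer" does not apply and no stereochemistry needs to be set.
2. The last step is hydrogenolysis of the 5- and 7-O-benzyl ethers of **12**. Ester **12** comes from a proposed new C8–H isovaleroyloxylation of 5,7-bis(benzyloxy)-3,6,4'-trimethoxyflavone **11**, in which C8 is the only free ring-A position.
3. Flavone **11** comes from O-methylation of flavonol **10**. Flavonol **10** comes from an Algar–Flynn–Oyamada (AFO) cyclization of 2'-hydroxychalcone **9**, which closes ring C and puts oxygen on C3.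
4. Chalcone **9** comes from Claisen–Schmidt condensation of acetophenone **7** with anisaldehyde **8**, which brings in ring B.
5. Ring A (acetophenone **7**) is built from 4-O-methylgallic acid **1** by bis-benzylation, reduction, oxidation to the aldehyde, Dakin-type Baeyer–Villiger oxidation to the phenol, and BF3 acetylation. The rings are made in the order A, then B (added at the chalcone), then C (AFO).

## Route

**Step 1**
Reactants: 1 (3,5-dihydroxy-4-methoxybenzoic acid)
Product: 2 (benzyl 3,5-bis(benzyloxy)-4-methoxybenzoate)
Conditions: BnBr (3.3 equiv), K2CO3, DMF, 60 °C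
Reagents that add atoms: benzyl bromide, BrCc1ccccc1
Why: Williamson O-alkylation of both phenols and the carboxylate gives one symmetric, fully benzyl-protected compound. No stereocenters are involved.

**Step 2**
Reactants: 2
Product: 3 ([3,5-bis(benzyloxy)-4-methoxyphenyl]methanol)
Conditions: LiAlH4, THF, 0 °C to rt
Reagents that add atoms: none
Why: Ester-to-alcohol reduction leaves the aryl benzyl ethers untouched. The benzyl alcohol by-product is removed by chromatography.

**Step 3**
Reactants: 3
Product: 4 (3,5-bis(benzyloxy)-4-methoxybenzaldehyde)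
Conditions: activated MnO2, CH2Cl2, rt
Reagents that add atoms: none
Why: MnO2 selectively oxidizes the electron-rich benzylic alcohol to the aldehyde without over-oxidation.

**Step 4**
Reactants: 4
Product: 5 (3,5-bis(benzyloxy)-4-methoxyphenyl formate)
Conditions: mCPBA, CH2Cl2, 0 °C to rt
Reagents that add atoms: mCPBA, O=C(OO)c1cccc(Cl)c1
Why: In this Dakin-type Baeyer–Villiger oxidation the electron-rich aryl group migrates in preference to hydride, so the aldehyde becomes the aryl formate, as in the standard conversion of 3,4,5-trialkoxybenzaldehydes to phenols.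

**Step 5**
Reactants: 5
Product: 6 (3,5-bis(benzyloxy)-4-methoxyphenol)
Conditions: K2CO3, MeOH, rt
Reagents that add atoms: none
Why: Base methanolysis of the formate ester releases the phenol and leaves the benzyl ethers intact.

**Step 6**
Reactants: 6
Product: 7 (1-[4,6-bis(benzyloxy)-2-hydroxy-5-methoxyphenyl]ethan-1-one)
Conditions: AcOH, BF3·OEt2, 40–50 °C
Reagents that add atoms: acetic acid, CC(=O)O
Why: This is a Nencki-type BF3-mediated C-acetylation of an electron-rich phenol. The two positions ortho to OH are equivalent by symmetry, so one regioisomer forms, and the 2'-OH···O=C hydrogen bond stabilizes the product.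

**Step 7**
Reactants: 7, 8 (4-methoxybenzaldehyde)
Product: 9 ((E)-1-[4,6-bis(benzyloxy)-2-hydroxy-5-methoxyphenyl]-3-(4-methoxyphenyl)prop-2-en-1-one)
Conditions: 50% aq. KOH, EtOH, rt, 24–48 h
Reagents that add atoms: none
Why: Claisen–Schmidt aldol condensation followed by dehydration gives the thermodynamically favored E-enone.

**Step 8**
Reactants: 9
Product: 10 (5,7-bis(benzyloxy)-3-hydroxy-6,4'-dimethoxyflavone)
Conditions: 30% H2O2, aq. NaOH, MeOH/THF, 0 °C to rt
Reagents that add atoms: hydrogen peroxide, OO
Why: In the Algar–Flynn–Oyamada reaction, nucleophilic epoxidation of the enone is followed by phenoxide opening of the epoxide and oxidation to the flavonol. The product is planar and achiral, so any transient stereocenters are lost.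

**Step 9**
Reactants: 10
Product: 11 (5,7-bis(benzyloxy)-3,6,4'-trimethoxyflavone)
Conditions: MeI, K2CO3, DMF, rt
Reagents that add atoms: methyl iodide, CI
Why: The acidic 3-OH is the only free hydroxyl, so Williamson O-methylation occurs only there.

**Step 10 (new step)**
Reactants: 11
Product: 12 (5,7-bis(benzyloxy)-3,6,4'-trimethoxyflavon-8-yl 3-methylbutanoate)
Conditions: PhIO (1.5 equiv), isovaleric acid (5 equiv), BF3·OEt2 (2 equiv), CH2Cl2, –20 to 0 °C, 2 h
Reagents that add atoms: isovaleric acid, CC(C)CC(=O)O
Why: Proposed new method: oxidative C8–H acyloxylation of a fully alkoxylated flavone A ring, which forms the C8–O bond and completes the hexasubstituted ring A. PhIO, BF3 and the carboxylic acid give a cationic PhI(O2CR)+ species that oxidizes the most electron-rich arene (ring A: 5-OBn, 6-OMe, 7-OBn, 8a-OAr) by single-electron transfer or aryl-iodane formation. The resulting radical cation or Wheland-type intermediate is attacked by isovalerate at C8, which is the only free A-ring carbon, para to 5-OBn and ortho to 7-OBn. Loss of H+ and PhI (with one more electron in the radical-cation pathway) restores aromaticity and gives the aryl ester. The closest known reactions are hypervalent-iodine/BF3 oxidative nucleophilic substitution of electron-rich arenes and electro-oxidative C–H acyloxylation of anisoles. It is new because it has not been shown on a chromone A ring, where the 4-carbonyl deactivates the ring. Capping all phenols as ethers avoids quinone and ortho-quinol formation. No stereocenter is formed.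

**Step 11**
Reactants: 12
Product: 13 (target, 5,7,8-trihydroxy-3,6,4'-trimethoxyflavone 8-isovalerate)
Conditions: H2 (1 atm), 10% Pd/C, EtOAc/MeOH, rt, 2–3 h
Reagents that add atoms: none
Why: Hydrogenolysis removes both benzyl ethers under neutral conditions. The aryl ester, the two OMe groups and the flavone C2=C3 bond survive at 1 atm. Assumption: the 8-O-acyl isomer is the thermodynamically preferred 7,8-catechol monoester, because the free 7-OH is the more acidic, vinylogous-acid oxygen. Acyl migration is minimized by the neutral, short reaction and the absence of base.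

## Compound list

1 | 3,5-dihydroxy-4-methoxybenzoic acid | COc1c(O)cc(C(=O)O)cc1O | starting material
2 | benzyl 3,5-bis(benzyloxy)-4-methoxybenzoate | COc1c(OCc2ccccc2)cc(C(=O)OCc2ccccc2)cc1OCc1ccccc1 | intermediate
3 | [3,5-bis(benzyloxy)-4-methoxyphenyl]methanol | COc1c(OCc2ccccc2)cc(CO)cc1OCc1ccccc1 | intermediate
4 | 3,5-bis(benzyloxy)-4-methoxybenzaldehyde | COc1c(OCc2ccccc2)cc(C=O)cc1OCc1ccccc1 | intermediate
5 | 3,5-bis(benzyloxy)-4-methoxyphenyl formate | COc1c(OCc2ccccc2)cc(OC=O)cc1OCc1ccccc1 | intermediate
6 | 3,5-bis(benzyloxy)-4-methoxyphenol | COc1c(OCc2ccccc2)cc(O)cc1OCc1ccccc1 | intermediate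
7 | 1-[4,6-bis(benzyloxy)-2-hydroxy-5-methoxyphenyl]ethan-1-one | CC(=O)c1c(O)cc(OCc2ccccc2)c(OC)c1OCc1ccccc1 | intermediate
8 | 4-methoxybenzaldehyde | COc1ccc(C=O)cc1 | starting material
9 | (E)-1-[4,6-bis(benzyloxy)-2-hydroxy-5-methoxyphenyl]-3-(4-methoxyphenyl)prop-2-en-1-one | COc1ccc(/C=C/C(=O)c2c(O)cc(OCc3ccccc3)c(OC)c2OCc2ccccc2)cc1 | intermediate
10 | 5,7-bis(benzyloxy)-3-hydroxy-6,4'-dimethoxyflavone | COc1ccc(-c2oc3cc(OCc4ccccc4)c(OC)c(OCc4ccccc4)c3c(=O)c2O)cc1 | intermediate
11 | 5,7-bis(benzyloxy)-3,6,4'-trimethoxyflavone | COc1ccc(-c2oc3cc(OCc4ccccc4)c(OC)c(OCc4ccccc4)c3c(=O)c2OC)cc1 | intermediate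
12 | 5,7-bis(benzyloxy)-3,6,4'-trimethoxyflavon-8-yl 3-methylbutanoate | COc1ccc(-c2oc3c(OC(=O)CC(C)C)c(OCc4ccccc4)c(OC)c(OCc4ccccc4)c3c(=O)c2OC)cc1 | intermediate
13 | 5,7,8-trihydroxy-3,6,4'-trimethoxyflavone 8-isovalerate (achiral) | COc1ccc(-c2oc3c(OC(=O)CC(C)C)c(O)c(OC)c(O)c3c(=O)c2OC)cc1 | target

## Totals

- Total steps: 11.
- Longest linear sequence: 11 steps (1 → 2 → 3 → 4 → 5 → 6 → 7 → 9 → 10 → 11 → 12 → 13). Anisaldehyde 8 joins at step 7.

## Three steps most likely to fail

1. **Step 10 (new C8–H isovaleroyloxylation).** Over-oxidation, oxidation of the benzyl ethers, B-ring attack, or BF3 cleavage of 5-OBn may compete with the desired reaction, and the chromone carbonyl deactivates ring A.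
   - Fallback (known chemistry, changes the approach): Rieche formylation of 11 at C8 (Cl2CHOMe, TiCl4), then Dakin-type Baeyer–Villiger oxidation (mCPBA) and methanolysis to the 8-OH flavone. Acylate with isovaleryl chloride/pyridine, then run step 11.
2. **Step 8 (AFO).** Aurone formation or low yield is possible with the 6'-OBn chalcone.
   - Fallback (changes the approach): Houben–Hoesch reaction of phenol 6 with MeOCH2CN gives the ω-methoxy-2'-hydroxyacetophenone. Baker–Venkataraman reaction with anisoyl chloride and acid cyclodehydration then give 3-methoxyflavone 11 directly, replacing steps 6–9.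
3. **Step 6 (BF3/AcOH acetylation).** The benzyl ethers may cleave or migrate under the Lewis acid.
   - Fallback (changes the approach): protect phenol 6 as its MOM ether and lithiate directed at C2, between OMOM and OBn. Quench with N-methoxy-N-methylacetamide and remove the MOM group with HCl/MeOH to give 7.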